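Count doublings.

| flask | solid substrate | coupling partner | remark | time |
|---|---|---|---|---|
| east | 0.50 M | 1.6 M | run made earlier |  |
| north | 0.50 M | 1.9 M | run made earlier |  |
| north-west | 0.50 M | 3 M | run made earlier |  |
| south | 0.28 M | 2.5 M | run made earlier |  |
| delta | 0.50 M | 2.50 M |  | 25 h |
| alpha | 0.12 M | 1.50 M |  | 100 h |

| east: time / h | east: product / % | north: time / h | north: product / % | north-west: time / h | north-west: product / % | south: time / h | south: product / % |
|---|---|---|---|---|---|---|---|
| 1.33 | 0 | 2.00 | 0 | 1.33 | 0 | 2.00 | 0.9 |
| 3.00 | 0 | 6.00 | 1.3 | 3.00 | 0.6 | 6.00 | 2.9 |
| 8.00 | 2.1 | 12.0 | 5.6 | 8.00 | 4.0 | 12.0 | 16.6 |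
| 20.0 | 20.5 | 20.0 | 29.2 | 20.0 | 74.5 | 20.0 | 64.8 |

(scatter of a reading: 0.3 percentage points)

* the winner by amount of product, in percent of the solid substrate charged; "neither" if no more than 2 percentage points parts them (delta / alpha / neither)
* how much product is there at the end, in percent of the solid substrate charged: delta
* how much product is there at the end, in percent of the solid substrate charged: alpha

- solid, in amounts per volume of the solution: solid substrate
- steps thought possible: starting material + coupling partner + product -> 2 product; starting material + coupling partner -> product; solid substrate <-> starting material
- at the start none of the solid substrate is in solution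
- what has only dissolved of solid substrate counts as not reacted

The south run is the one to read, since it carries the partner charge of delta. Its first row, 0.9%, lies close to the scatter of 0.3 percentage points. From 6.00 h to 12.0 h the product fraction climbs from 2.9% to 16.6% of the charge, a doubling every 2.38 h. The last row, 64.8% at 20.0 h, gives a longer interval, 4.07 h. This reading is the doubling time of the product, the hours in which the converted fraction doubles during autocatalysis, and it covers the high-conversion stretch that delta still has to run.

My own reckoning assumes that equal partner and equal time give equal molar product while solid remains. South's product at 12.0 h is then 9.30% of delta's charge. Delta's remaining time holds 3.19 doublings, and reaching the full charge takes 3.43, so delta falls short, at 85.0%. The east run's last two rows give a doubling time of 3.65 h, and alpha's time holds 27.4 of these. Alpha's partner charge is smaller than the east run's, which may lengthen each one, but this reckoning still puts alpha near completion and ahead.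

The forecast names alpha, with 80% for delta and 97% for alpha, on the ground that “Growth then slows as dissolution and depletion bite”. For delta, my reckoning lies higher.

The simulation gives alpha as the winner, with 89.3% for delta and 98.5% for alpha.

    starting material + coupling partner + product → 2 product (k = 0.00651 M⁻² min⁻¹)
    starting material + coupling partner → product (k = 4.98 × 10⁻⁵ M⁻¹ min⁻¹)
    solid substrate ⇌ starting material, rate k3*(cs3 - [starting material]) while solid is left; crystals form when [starting material] > cs3 (solubility = 0.350 M, k = 0.00227 min⁻¹)

Alpha leads mainly because of its longer time: without that difference it stands at 22.2%, not 98.5%. Delta climbs from 10.8% at 12.5 h to 89.3% at 25.0 h, a doubling time of 4.10 h beside the 4.07 h read from south. For the neighbour flask with 0.85 M of solid substrate, the same reckoning gives 5.47% of its larger charge at 12.0 h, so the same 3.19 doublings reach 49.9%. The computed result for it is 56.2%.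

The readings come from a simulation with made-up constants, and the scatter is random.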